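Compound numbers are those of the compound list after the steps.

## Analysis of the target

Balanophonin (16) is a 2,3-dihydro-1-benzofuran (O1, C2, C3, C3a, C4 to C7, C7a) of the 8–5' neolignan family. C2 carries the 4-hydroxy-3-methoxyphenyl ring (ring A), C3 a hydroxymethyl group, and the benzo ring (ring B) an (E)-propenal chain at C5 and a methoxy group at C7. The only stereocentres are C2 (R) and C3 (S); they are adjacent, both benzylic, and the aryl and CH2OH groups are trans. The enal is a Michael acceptor that cannot pass through organolithium chemistry or long exposure to basic fluoride. The free ring A phenol lies para to the benzylic C2–O1 bond, so base (through a quinone methide) or strong acid (through a benzylic cation) can open the furan ring and endanger C2. The difficulty is therefore not size but absolute control of two contiguous benzylic centres on a flat, electron-rich frame that offers no handle to a chiral reagent. The plan rests on one feature: the C2–C3 bond is formally the C2=C3 double bond of a benzofuran to which an aryl group (at C2) and a one-carbon oxygenated unit (at C3) have been added on opposite faces, with a hydrogen left on C2 where boron can sit during the addition. Ring B, with bromine standing in for the C5 side chain and the C7 methoxy group in place, can then be an ordinary benzofuran.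

## Retrosynthetic reasoning

**16 from 15.** The last bond cut is the O–CH2 bond of a methoxymethyl ether on the ring A phenol. The phenol stays masked to the end because a free para-phenol labilises C2–O1. An acetal is chosen because it must survive an aryllithium, fluoride and carbonate base. A silyl ether here would be lost to the fluoride that removes boron and would release a para-phenoxide next to the C–B bond. The forward step is a dilute-acid hydrolysis that the enal tolerates.

**15 from 12 and 13.** The C5–C(alkene) bond is cut. The enal is added late because it would not survive the organolithium and fluoride steps, while the C5 bromide of 12 is an inert placeholder through all of them. The forward reaction is a Heck coupling, with the aldehyde carried as the diethyl acetal 13 (free acrolein polymerises under hot basic conditions) and released by acid through 14.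

**12 from 10.** The C2–H bond is traced back to a C2–B bond and the free CH2OH to its silyl ether. The forward step must replace boron by hydrogen with retention, so that H takes the place boron held (cis to the C3 substituent) and the aryl group stays trans. Fluoride does this and then cleaves the silyl ether, passing through 11.

**10 from 5, 6 and 7 (key disconnection).** The C2–aryl and C3–CH2 bonds are cut together. This returns the flat boronic ester 5, the aryl bromide 6 (as aryllithium 8) and the chloromethyl silyl ether 7. Cutting here, and not inside ring B or at C2–O1, removes both stereocentres and both non-ring skeletal bonds in one operation. In the forward direction, 8 adds to boron to give boronate 9; a catalyst-bound cation equivalent from 7 attacks C3; the aryl group shifts from boron to C2 on the opposite face. The trans relationship is therefore mechanistic, and only the face of attack at C3 has to be controlled by the chiral catalyst.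

**5 from 4, 4 from 3, 3 from 1 and 2.** The C2–B bond comes from C–H borylation of benzofuran 4, whose only unhindered, activated C–H bond is at C2. The furan ring of 4 is cut at C3–C3a (acid cyclodehydration of acetal 3) and at the ether O–CH2 bond (alkylation of phenol 1 with 2). Because C2 and C4 of 1 are occupied, ring closure can occur only at the position that places Br at C5 and OMe at C7.

**6 from 1.** The second fragment is the same phenol 1, protected as its methoxymethyl ether. Both halves of the molecule therefore come from one commodity phenol.

## Alternatives that were turned down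

**Alternative 1:** gold-catalysed furan–yne phenol synthesis.
- Disconnection: ring B is cut at C3a–C7a and C6–C7, leading back to the acyclic ethynyl ether A1, which already holds both stereocentres and a 4-substituted 2-furyl group.
- Forward key step: Ph3PAuNTf2 activates the alkynyl ether, the furan carbon attacks the oxygen-bearing alkyne carbon, and rearrangement through oxepine and arene oxide stages joins the far furan carbon to the alkyne terminus. Both fused rings and the C7 phenol of A2 form at once.
- For: one catalytic step at ambient temperature builds the whole bicycle; the C7 oxygen appears where it is needed; the reaction type is well established for furan–ynes. On ring construction and ring B regiochemistry this alternative is stronger than the chosen route, which builds no ring in its key step.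
- Against: A1 is a 1-alkynyl ether of a para-alkoxybenzylic secondary alcohol, a class prone to ionisation and to thermal loss of ketene; its gold-activated form is a ketene-oxonium-like species that adventitious nucleophiles can intercept. The anti-configured stereocentres must be made beforehand by acyclic stereocontrol. A2 still lacks the C7 methyl group and the entire propenal chain: methylation, selective desilylation, oxidation, two-carbon olefination and two deprotections remain.
- Comparison: an estimated fifteen or more steps against eight. The chosen route takes ring B fully substituted from 1 and spends its one difficult step on the stereocentres themselves.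

**Alternative 2:** oxidative ring contraction of an enantioenriched flavanone.
- Disconnection: the C3–C3a bond, leading back to the (2R)-flavanone A3.
- Forward key step: PhI(OAc)2 and H2SO4 in HC(OMe)3 ketalise A3, place trivalent iodine at C3, and ring B migrates from the former carbonyl carbon to C3, contracting the ring and giving the trans methyl ester A4.
- For: this is a known reaction type on flavanones; C2 directs C3 to the trans arrangement; A4 carries the same bromide and is one reduction from the CH2OH group. On methodological risk of the key step this alternative is stronger than the chosen one.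
- Against: the enantiopurity rests on a separate asymmetric synthesis of A3. A3's single stereocentre is exposed to the strong acid of the key step, where flavanones with electron-rich 2-aryl groups racemise by reversible opening to the hydroxychalcone. The electron-rich 2-aryl group can itself migrate (the isoflavone pathway) or be attacked by the iodane, which is why its phenol must be deactivated as the pivalate. The bromine-bearing ring B is a reluctant migrating group.
- Comparison: with four or five steps to A3, then contraction, reduction, Heck coupling and deacylation, the length is similar to the chosen route. The chosen route instead creates both centres in one catalyst-controlled event from achiral, flat fragments and never exposes a stereocentre to strong acid.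

**Alternative 3:** ring B by pyrone cycloaddition and CO2 extrusion.
- Disconnection: ring B is cut at C3a–C4 and C7–C7a, leading back to the silyl ketene acetal A5 and methyl 3-bromocoumalate A6.
- Forward key step: a thermal inverse-demand [4+2] cycloaddition, then loss of CO2 and silanol, gives the arene A7.
- For: the stereocentres are set on a small lactone framework by established chemistry and are not touched afterwards; the polarisation of both partners fixes the regiochemistry; the route is convergent. On security of the stereochemistry before the key step this alternative is stronger.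
- Against: A7 is wrongly functionalised for this target. It has bromine at C7, where a hindered C–O coupling must install OMe, and an ester at C5, which must be reduced and homologated to the enal; with deprotections this is six or more further steps. A5 needs its own multistep asymmetric synthesis. In the aromatisation, loss of the ring oxygen (opening the dihydrofuran) competes with loss of silanol.
- Comparison: roughly fifteen steps against eight. The chosen route starts with ring B correctly substituted and forms the two stereocentres and two skeletal bonds together.

Key step: step 5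

Assumptions on the chemistry:
- The sense of induction of the chiral thiourea in step 5 cannot be predicted. The catalyst is 1-[3,5-bis(trifluoromethyl)phenyl]-3-[(2S)-3,3-dimethyl-1-oxo-1-[(2R)-2-phenylpyrrolidin-1-yl]butan-2-yl]thiourea or its mirror image, whichever leads to the (2R,3S) series.
- Compounds 7 and 13 are taken as articles of commerce.

## Route

Step 1
Reactants: 1 4-bromo-2-methoxyphenol; 2 bromoacetaldehyde diethyl acetal
Product: 3 4-bromo-1-(2,2-diethoxyethoxy)-2-methoxybenzene
Conditions: K2CO3, DMF, 120 °C
Reagents that add atoms: none
Why: Williamson ether synthesis; the phenoxide displaces the primary bromide, and the acetal and aryl bromide are inert to carbonate.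

Step 2
Reactants: 3 4-bromo-1-(2,2-diethoxyethoxy)-2-methoxybenzene
Product: 4 5-bromo-7-methoxy-1-benzofuran
Conditions: polyphosphoric acid, PhCl, 120 °C
Reagents that add atoms: none
Why: Acid-mediated cyclodehydration (intramolecular Friedel–Crafts attack of the oxocarbenium ion, then loss of ethanol); the only free position ortho to the ether oxygen is used, which fixes Br at C5 and OMe at C7.

Step 3
Reactants: 4 5-bromo-7-methoxy-1-benzofuran
Product: 5 2-(5-bromo-7-methoxy-1-benzofuran-2-yl)-4,4,5,5-tetramethyl-1,3,2-dioxaborolane
Conditions: [Ir(cod)OMe]2 (1.5 mol %), 4,4'-di-tert-butyl-2,2'-bipyridine (3 mol %), B2pin2 (1.0 equiv), THF, 50 °C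
Reagents that add atoms: bis(pinacolato)diboron, CC1(C)OB(OC1(C)C)B1OC(C)(C)C(C)(C)O1
Why: Iridium-catalysed C–H borylation; the C2–H bond next to the furan oxygen is the most reactive, C4–H and C6–H are each flanked by two substituents, and aryl bromides are tolerated.

Step 4
Reactants: 1 4-bromo-2-methoxyphenol
Product: 6 4-bromo-2-methoxy-1-(methoxymethoxy)benzene
Conditions: MeOCH2Cl, i-Pr2NEt, CH2Cl2, 0 °C to rt
Reagents that add atoms: chloromethyl methyl ether, COCCl
Why: O-alkylation of the phenol with an alpha-chloro ether gives the methoxymethyl acetal, which is stable to organolithiums, fluoride and carbonate and is removed by dilute acid.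

Step 5
Reactants: 6 4-bromo-2-methoxy-1-(methoxymethoxy)benzene; 5 2-(5-bromo-7-methoxy-1-benzofuran-2-yl)-4,4,5,5-tetramethyl-1,3,2-dioxaborolane; 7 (triisopropylsiloxy)methyl chloride
Product: 10 2-[(2R,3S)-5-bromo-7-methoxy-2-[3-methoxy-4-(methoxymethoxy)phenyl]-3-{[tri(propan-2-yl)silyl]oxymethyl}-2,3-dihydro-1-benzofuran-2-yl]-4,4,5,5-tetramethyl-1,3,2-dioxaborolane, via aryllithium 8 (not isolated), via lithium boronate 9 (not isolated)
Conditions: 6, t-BuLi (2.0 equiv), Et2O, −78 °C; 5 (1.05 equiv), −78 °C; then 7, chiral amido-thiourea (10 mol %), TBME–toluene, −78 °C
Reagents that add atoms: none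
Why: Proposed new method: bromine–lithium exchange on 6 gives 8, which adds to the boron of 5 faster than it exchanges with the ring B bromide, and the resulting boronate 9 is an enol ether whose C3 is made strongly nucleophilic by O1 and by the anionic boron on C2. The thiourea binds the chloride of 7 and presents a silyloxymethyl cation equivalent to C3 (C3–CH2 bond); as positive charge builds at C2, where O1 stabilises it, the guaiacyl group shifts from boron to C2 (C2–aryl bond) antiperiplanar to the new bond at C3. The closest known reactions are the three-component dearomative couplings of indol-2-yl and furan-2-yl boronate complexes with carbon electrophiles and the enantioselective anion-binding catalysis of alpha-chloro ethers; their combination on a benzofuran-2-yl boronate has not been shown. No ring is closed: the furan ring is dearomatised and two skeletal bonds are formed. C3 is set by the face on which the catalyst-bound electrophile approaches (catalyst control), and C2 follows stereospecifically from the anti migration, which places the aryl group trans to the CH2O group and boron cis to it. The step needs attack at C3 to outrun ipso attack on the guaiacyl ring and the uncatalysed alkylation; the enol ether carbon is the most electron-rich site, the pinacol oxygen atoms do not migrate, and low temperature in a weakly coordinating solvent slows the background path. 5 is used in slight excess so that no 8 remains to be alkylated by 7.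

Step 6
Reactants: 10 2-[(2R,3S)-5-bromo-7-methoxy-2-[3-methoxy-4-(methoxymethoxy)phenyl]-3-{[tri(propan-2-yl)silyl]oxymethyl}-2,3-dihydro-1-benzofuran-2-yl]-4,4,5,5-tetramethyl-1,3,2-dioxaborolane
Product: 12 [(2R,3S)-5-bromo-7-methoxy-2-[3-methoxy-4-(methoxymethoxy)phenyl]-2,3-dihydro-1-benzofuran-3-yl]methanol, via silyl ether 11 (not isolated)
Conditions: Bu4NF·3H2O (1.5 equiv), toluene, 45 °C; then THF, Bu4NF·3H2O (2 equiv), rt
Reagents that add atoms: none
Why: Fluoride-promoted protodeboronation of a tertiary benzylic boronic ester: fluoride forms the boron ate complex and hydrate water delivers the proton to C2 on the face that boron leaves (retention), so H ends cis to the C3 substituent and the aryl group stays trans. The further fluoride then cleaves the primary silyl ether; the acetal and the aryl bromide are inert.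

Step 7
Reactants: 12 [(2R,3S)-5-bromo-7-methoxy-2-[3-methoxy-4-(methoxymethoxy)phenyl]-2,3-dihydro-1-benzofuran-3-yl]methanol; 13 acrolein diethyl acetal
Product: 15 (2E)-3-[(2R,3S)-3-(hydroxymethyl)-7-methoxy-2-[3-methoxy-4-(methoxymethoxy)phenyl]-2,3-dihydro-1-benzofuran-5-yl]prop-2-enal, via diethyl acetal 14 (not isolated)
Conditions: Pd(OAc)2 (3 mol %), Bu4NOAc, K2CO3, KCl, DMF, 90 °C; then 1 M HCl, THF, rt
Reagents that add atoms: water, O
Why: Heck reaction: zerovalent palladium formed from Pd(OAc)2 inserts into the C5–Br bond, the aryl group adds to the terminal carbon of 13, and beta-hydride elimination towards the ring gives the E-configured acetal 14, which brief dilute acid hydrolyses to the enal. The acetate/carbonate/chloride medium is the known combination that favours the cinnamaldehyde acetal over the ester; the stereocentres and the methoxymethyl ether are untouched.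

Step 8
Reactants: 15 (2E)-3-[(2R,3S)-3-(hydroxymethyl)-7-methoxy-2-[3-methoxy-4-(methoxymethoxy)phenyl]-2,3-dihydro-1-benzofuran-5-yl]prop-2-enal
Product: 16 balanophonin, (2E)-3-[(2R,3S)-2-(4-hydroxy-3-methoxyphenyl)-3-(hydroxymethyl)-7-methoxy-2,3-dihydro-1-benzofuran-5-yl]prop-2-enal
Conditions: 2 M aq. HCl, THF, 45 °C
Reagents that add atoms: none
Why: Acid hydrolysis of the aryl methoxymethyl ether (acetal cleavage); the enal, the primary alcohol and the methyl ethers are stable to dilute acid at this temperature, and the trans isomer is the thermodynamically preferred one, so C2 and C3 are not at risk.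

## Compound list

1 | 4-bromo-2-methoxyphenol | COc1cc(Br)ccc1O | starting material
2 | bromoacetaldehyde diethyl acetal (2-bromo-1,1-diethoxyethane) | CCOC(CBr)OCC | starting material
3 | 4-bromo-1-(2,2-diethoxyethoxy)-2-methoxybenzene | CCOC(COc1ccc(Br)cc1OC)OCC | intermediate
4 | 5-bromo-7-methoxy-1-benzofuran | COc1cc(Br)cc2ccoc12 | intermediate
5 | 2-(5-bromo-7-methoxy-1-benzofuran-2-yl)-4,4,5,5-tetramethyl-1,3,2-dioxaborolane | COc1cc(Br)cc2cc(B3OC(C)(C)C(C)(C)O3)oc12 | intermediate
6 | 4-bromo-2-methoxy-1-(methoxymethoxy)benzene | COCOc1ccc(Br)cc1OC | intermediate
7 | (triisopropylsiloxy)methyl chloride | ClCO[Si](C(C)C)(C(C)C)C(C)C | starting material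
8 | [3-methoxy-4-(methoxymethoxy)phenyl]lithium | [Li]c1ccc(OCOC)c(OC)c1 | intermediate (not isolated)
9 | lithium (5-bromo-7-methoxy-1-benzofuran-2-yl)[3-methoxy-4-(methoxymethoxy)phenyl](pinacolato)borate | [Li+].COCOc1ccc(cc1OC)[B-]1(OC(C)(C)C(C)(C)O1)c1cc2cc(Br)cc(OC)c2o1 | intermediate (not isolated)
10 | 2-[(2R,3S)-5-bromo-7-methoxy-2-[3-methoxy-4-(methoxymethoxy)phenyl]-3-{[tri(propan-2-yl)silyl]oxymethyl}-2,3-dihydro-1-benzofuran-2-yl]-4,4,5,5-tetramethyl-1,3,2-dioxaborolane (aryl and CH2O groups trans) | COc1cc([C@]2(B4OC(C)(C)C(C)(C)O4)Oc3c(OC)cc(Br)cc3[C@H]2CO[Si](C(C)C)(C(C)C)C(C)C)ccc1OCOC | intermediate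
11 | {[(2R,3S)-5-bromo-7-methoxy-2-[3-methoxy-4-(methoxymethoxy)phenyl]-2,3-dihydro-1-benzofuran-3-yl]methoxy}tri(propan-2-yl)silane | COc1cc([C@@H]2Oc3c(OC)cc(Br)cc3[C@H]2CO[Si](C(C)C)(C(C)C)C(C)C)ccc1OCOC | intermediate (not isolated)
12 | [(2R,3S)-5-bromo-7-methoxy-2-[3-methoxy-4-(methoxymethoxy)phenyl]-2,3-dihydro-1-benzofuran-3-yl]methanol | COc1cc([C@@H]2Oc3c(OC)cc(Br)cc3[C@H]2CO)ccc1OCOC | intermediate
13 | acrolein diethyl acetal (3,3-diethoxyprop-1-ene) | C=CC(OCC)OCC | starting material
14 | [(2R,3S)-5-[(1E)-3,3-diethoxyprop-1-en-1-yl]-7-methoxy-2-[3-methoxy-4-(methoxymethoxy)phenyl]-2,3-dihydro-1-benzofuran-3-yl]methanol | COc1cc([C@@H]2Oc3c(OC)cc(/C=C/C(OCC)OCC)cc3[C@H]2CO)ccc1OCOC | intermediate (not isolated)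
15 | (2E)-3-[(2R,3S)-3-(hydroxymethyl)-7-methoxy-2-[3-methoxy-4-(methoxymethoxy)phenyl]-2,3-dihydro-1-benzofuran-5-yl]prop-2-enal | COc1cc([C@@H]2Oc3c(OC)cc(/C=C/C=O)cc3[C@H]2CO)ccc1OCOC | intermediate
16 | balanophonin, (2E)-3-[(2R,3S)-2-(4-hydroxy-3-methoxyphenyl)-3-(hydroxymethyl)-7-methoxy-2,3-dihydro-1-benzofuran-5-yl]prop-2-enal | COc1cc([C@@H]2Oc3c(OC)cc(/C=C/C=O)cc3[C@H]2CO)ccc1O | target

## Step count and least certain steps

Total: 8 steps. Longest linear sequence: 7 steps (steps 1, 2, 3, 5, 6, 7, 8); step 4 is a one-step branch.

**Step 5 (key step, proposed new method).**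
- What may go wrong: facial discrimination at C3 may be poor, because the prochiral element sits on the nucleophile and the very nucleophilic boronate can be alkylated by 7 without the catalyst; the lithium cation and ether solvent can also compete for the hydrogen-bond donor. Ipso attack of the electrophile on the electron-rich guaiacyl ring, or alkylation of unreacted aryllithium, would lower conversion to the three-component product.
- Fallback (known chemistry), from 5 and 6, returning at 12:
  - Oxidation of 5 with NaBO3·4H2O in THF/water and acidic work-up should give 5-bromo-7-methoxy-1-benzofuran-2(3H)-one F1.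
  - Acid-catalysed methanolysis opens the lactone to methyl 2-(5-bromo-2-hydroxy-3-methoxyphenyl)acetate F2.
  - Bromine–lithium exchange on 6 with t-BuLi and trapping with paraformaldehyde gives [3-methoxy-4-(methoxymethoxy)phenyl]methanol F3.
  - A Mitsunobu reaction (PPh3, diisopropyl azodicarboxylate) joins F3 to the phenol of F2, giving methyl 2-[5-bromo-3-methoxy-2-{[3-methoxy-4-(methoxymethoxy)phenyl]methoxy}phenyl]acetate F4.
  - Diazo transfer (4-acetamidobenzenesulfonyl azide, DBU, MeCN) gives methyl 2-[5-bromo-3-methoxy-2-{[3-methoxy-4-(methoxymethoxy)phenyl]methoxy}phenyl]-2-diazoacetate F5.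
  - Dirhodium tetrakis[N-phthaloyl-tert-leucinate], Rh2(S-PTTL)4 or its mirror image (whichever gives the 2R series), inserts the carbene into the benzylic C–H bond at low temperature. This gives the cis ester methyl (2R,3S)-5-bromo-7-methoxy-2-[3-methoxy-4-(methoxymethoxy)phenyl]-2,3-dihydro-1-benzofuran-3-carboxylate F6.
  - NaOMe in MeOH epimerises C3 to the trans ester methyl (2R,3R)-5-bromo-7-methoxy-2-[3-methoxy-4-(methoxymethoxy)phenyl]-2,3-dihydro-1-benzofuran-3-carboxylate F7.
  - LiBH4 in THF reduces the ester to 12.

**Step 6.**
- What may go wrong: incomplete retention in the C–B protonolysis. If the C–B bond breaks before the proton arrives, the planar benzylic alpha-oxy carbanion is protonated from the face away from the C3 substituent, eroding the trans configuration at C2.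
- Fallback, from 12 (as obtained, whatever its C2 purity), returning at 16: the material is carried through steps 7 and 8, and C2 is corrected thermodynamically instead of kinetically. Longer exposure to the acid of step 8, or a brief treatment of 16 with CF3CO2H in CH2Cl2, ionises the C2–O1 bond reversibly to the para-hydroxybenzyl cation, which recloses to the more stable trans ring. C3 is not involved, so the enantiopurity set in step 5 is kept. No new compound is made.

**Step 7.**
- What may go wrong: slow oxidative addition into the electron-rich C5–Br bond (para to O1), and beta-hydride elimination towards the acetal carbon, which after hydrolysis would give the saturated ester instead of the enal.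
- Fallback, from 12, returning at 14: Suzuki–Miyaura coupling of 12 with commercial 2-[(1E)-3,3-diethoxyprop-1-en-1-yl]-4,4,5,5-tetramethyl-1,3,2-dioxaborolane (Pd(dppf)Cl2, K3PO4, dioxane/water, 80 °C). The E-alkene geometry and the oxidation level are then fixed in the reagent instead of by a carbopalladation. 14 is hydrolysed to 15 as in step 7. No new compound is made.

**Step 2.**
- What may go wrong: oligomerisation of the liberated aryloxyacetaldehyde, and low conversion because the closing position is only weakly activated (meta to OMe and to Br).
- Fallback, from 1, returning at 4: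
  - Iodination of 1 ortho to the hydroxyl group with N-iodosuccinimide gives 4-bromo-2-iodo-6-methoxyphenol F8.
  - Sonogashira coupling with ethynyltrimethylsilane at the iodide (Pd(PPh3)2Cl2, CuI, Et3N, DMF, 60 °C), with in situ 5-endo cyclisation of the phenol onto the alkyne, gives (5-bromo-7-methoxy-1-benzofuran-2-yl)trimethylsilane F9.
  - Bu4NF in THF removes the silyl group to give 4.

## Further compounds

F1 | step 5 | 5-bromo-7-methoxy-1-benzofuran-2(3H)-one | COc1cc(Br)cc2CC(=O)Oc12
F2 | step 5 | methyl 2-(5-bromo-2-hydroxy-3-methoxyphenyl)acetate | COC(=O)Cc1cc(Br)cc(OC)c1O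
F3 | step 5 | [3-methoxy-4-(methoxymethoxy)phenyl]methanol | COCOc1ccc(CO)cc1OC
F4 | step 5 | methyl 2-[5-bromo-3-methoxy-2-{[3-methoxy-4-(methoxymethoxy)phenyl]methoxy}phenyl]acetate | COC(=O)Cc1cc(Br)cc(OC)c1OCc1ccc(OCOC)c(OC)c1
F5 | step 5 | methyl 2-[5-bromo-3-methoxy-2-{[3-methoxy-4-(methoxymethoxy)phenyl]methoxy}phenyl]-2-diazoacetate | COC(=O)C(=[N+]=[N-])c1cc(Br)cc(OC)c1OCc1ccc(OCOC)c(OC)c1
F6 | step 5 | methyl (2R,3S)-5-bromo-7-methoxy-2-[3-methoxy-4-(methoxymethoxy)phenyl]-2,3-dihydro-1-benzofuran-3-carboxylate (cis) | COc1cc([C@@H]2Oc3c(OC)cc(Br)cc3[C@@H]2C(=O)OC)ccc1OCOC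
F7 | step 5 | methyl (2R,3R)-5-bromo-7-methoxy-2-[3-methoxy-4-(methoxymethoxy)phenyl]-2,3-dihydro-1-benzofuran-3-carboxylate (trans) | COc1cc([C@@H]2Oc3c(OC)cc(Br)cc3[C@H]2C(=O)OC)ccc1OCOC
F0 | step 6 | none | none
F0 | step 7 | none | none
F8 | step 2 | 4-bromo-2-iodo-6-methoxyphenol | COc1cc(Br)cc(I)c1O
F9 | step 2 | (5-bromo-7-methoxy-1-benzofuran-2-yl)trimethylsilane | COc1cc(Br)cc2cc([Si](C)(C)C)oc12
A1 | alternative 1 | (1R,2S)-3-(tert-butyldimethylsilyloxy)-1-(ethynyloxy)-1-[3-methoxy-4-(methoxymethoxy)phenyl]-2-[4-(triisopropylsilyloxymethyl)furan-2-yl]propane | C#CO[C@@H](c1ccc(OCOC)c(OC)c1)[C@H](CO[Si](C)(C)C(C)(C)C)c1cc(CO[Si](C(C)C)(C(C)C)C(C)C)co1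
A2 | alternative 1 | (2R,3S)-3-(tert-butyldimethylsilyloxymethyl)-2-[3-methoxy-4-(methoxymethoxy)phenyl]-5-(triisopropylsilyloxymethyl)-2,3-dihydro-1-benzofuran-7-ol (trans) | COc1cc([C@@H]2Oc3c(O)cc(CO[Si](C(C)C)(C(C)C)C(C)C)cc3[C@H]2CO[Si](C)(C)C(C)(C)C)ccc1OCOC
A3 | alternative 2 | 4-[(2R)-6-bromo-8-methoxy-4-oxo-3,4-dihydro-2H-chromen-2-yl]-2-methoxyphenyl 2,2-dimethylpropanoate | COc1cc([C@H]2CC(=O)c3cc(Br)cc(OC)c3O2)ccc1OC(=O)C(C)(C)C
A4 | alternative 2 | methyl (2R,3R)-5-bromo-7-methoxy-2-[3-methoxy-4-(pivaloyloxy)phenyl]-2,3-dihydro-1-benzofuran-3-carboxylate (trans) | COc1cc([C@@H]2Oc3c(OC)cc(Br)cc3[C@H]2C(=O)OC)ccc1OC(=O)C(C)(C)C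
A5 | alternative 3 | tert-butyl{[(4S,5R)-4-(tert-butyldimethylsilyloxymethyl)-5-[3-methoxy-4-(methoxymethoxy)phenyl]-4,5-dihydrofuran-2-yl]oxy}dimethylsilane | COc1cc([C@@H]2OC(O[Si](C)(C)C(C)(C)C)=C[C@H]2CO[Si](C)(C)C(C)(C)C)ccc1OCOC
A6 | alternative 3 | methyl 3-bromo-2-oxo-2H-pyran-5-carboxylate (methyl 3-bromocoumalate) | COC(=O)C1=COC(=O)C(Br)=C1
A7 | alternative 3 | methyl (2R,3S)-7-bromo-3-(tert-butyldimethylsilyloxymethyl)-2-[3-methoxy-4-(methoxymethoxy)phenyl]-2,3-dihydro-1-benzofuran-5-carboxylate (trans) | COc1cc([C@@H]2Oc3c(Br)cc(C(=O)OC)cc3[C@H]2CO[Si](C)(C)C(C)(C)C)ccc1OCOC
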